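**Plan**
- Retrosynthesis: the two MOM ethers and the O-methyl groups on O5 and O7 are removed first, then ring A is opened at C7–C8. This leaves a 4-pyranone (ring C) with a C5–C6–C7 keto ester chain on C4a and C8 as a methoxymethyl group on C8a.
- The chain is cut at C5–C6 (decarboxylative Claisen with a methoxymalonate half ester) and at C4a–C5 (carbonylation of a C–Br bond). Ring B is cut at C2–C1' (Suzuki coupling). This leads back to kojic acid, 2-methoxyresorcinol and dimethyl methoxymalonate.
- Enabling feature: ring C with its 3-oxygen and the C8 carbon on C8a is kojic acid dimethyl ether, and the C8 methylene is vinylogously acidic through the C8a=C4a double bond towards the C4 and C5 carbonyls. It can therefore act as the carbanion that closes ring A.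
- Forward: the ring B boronate is joined to the preformed, dihalogenated ring C, the keto ester chain is attached at C4a, ring A is closed last by C7–C8 bond formation, then two O-methylations and MOM removal follow.
- Stereochemistry: the target has no stereocentre. The sp3 centres of the chain and of the cyclised triketone are labile and disappear on aromatisation.

Key step: step 10

Remark: Ar = 4-methoxy-3,5-bis(methoxymethoxy)phenyl. Pyranones keep the kojic acid locants (CH2O carbon on C2, oxygen on C5), and flavone locants are used once ring A exists. The enolisable sp3 centres of the keto ester and of the cyclised triketone are assumed to be configurationally labile and are drawn without configuration.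

**Route**

Step 1
Reactants: 1 2-methoxyresorcinol (2-methoxybenzene-1,3-diol)
Product: 2 2-methoxy-1,3-bis(methoxymethoxy)benzene
Conditions: MOMCl (2.5 equiv), iPr2NEt (3 equiv), CH2Cl2, 0 °C to rt
Reagents that add atoms: chloromethyl methyl ether, COCCl
Why: Base-mediated O-alkylation (MOM ether formation) of both phenols should be clean, since the chloro ether is a very reactive electrophile and no other nucleophilic site is present.

Step 2
Reactants: 2 2-methoxy-1,3-bis(methoxymethoxy)benzene
Product: 3 2-[4-methoxy-3,5-bis(methoxymethoxy)phenyl]-4,4,5,5-tetramethyl-1,3,2-dioxaborolane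
Conditions: B2pin2 (1.0 equiv), [Ir(OMe)(cod)]2 (1.5 mol%), 4,4'-di-tert-butyl-2,2'-bipyridine (3 mol%), THF, 80 °C
Reagents that add atoms: bis(pinacolato)diboron, CC1(C)OB(OC1(C)C)B1OC(C)(C)C(C)(C)O1
Why: Iridium-catalysed aromatic C–H borylation is sterically controlled and should occur only at C5, the one C–H bond of this 1,2,3-trisubstituted arene that has no ortho substituent.

Step 3
Reactants: 4 kojic acid (5-hydroxy-2-(hydroxymethyl)-4H-pyran-4-one)
Product: 5 5-hydroxy-2-(hydroxymethyl)-6-iodo-4H-pyran-4-one
Conditions: NIS (1.05 equiv), DMF, 0 °C to rt, dark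
Reagents that add atoms: N-iodosuccinimide, O=C1CCC(=O)N1I
Why: Electrophilic iodination of the enol should go to C6, next to the free 5-hydroxyl, which is the position where kojic acid takes up electrophiles in halogenation, Mannich and aldol reactions.

Step 4
Reactants: 5 5-hydroxy-2-(hydroxymethyl)-6-iodo-4H-pyran-4-one
Product: 6 6-iodo-5-methoxy-2-(methoxymethyl)-4H-pyran-4-one
Conditions: MeI (6 equiv), Ag2O (3 equiv), DMF, rt, dark
Reagents that add atoms: iodomethane, CI
Why: Purdie methylation (Ag2O-promoted Williamson etherification) should cap both the acidic enol and the primary alcohol without a strong base that could attack the C–I bond or deprotonate the lateral CH2.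

Step 5
Reactants: 6 6-iodo-5-methoxy-2-(methoxymethyl)-4H-pyran-4-one
Product: 7 3-bromo-6-iodo-5-methoxy-2-(methoxymethyl)-4H-pyran-4-one
Conditions: NBS (1.05 equiv), DMF, rt, dark
Reagents that add atoms: N-bromosuccinimide, O=C1CCC(=O)N1Br
Why: Electrophilic bromination of a 4-pyranone should take place at C3, the β-carbon of the O1–C2=C3 enol ether and the only ring carbon still bearing hydrogen, as in the 3-bromination of 2-alkyl-4-pyranones and chromones.

Step 6
Reactants: 7 3-bromo-6-iodo-5-methoxy-2-(methoxymethyl)-4H-pyran-4-one; 3 2-[4-methoxy-3,5-bis(methoxymethoxy)phenyl]-4,4,5,5-tetramethyl-1,3,2-dioxaborolane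
Product: 8 3-bromo-5-methoxy-2-(methoxymethyl)-6-Ar-4H-pyran-4-one
Conditions: Pd(PPh3)4 (5 mol%), K3PO4 (2 equiv), 1,4-dioxane/H2O 10:1, 60 °C
Reagents that add atoms: none
Why: In this Suzuki–Miyaura coupling zerovalent palladium should insert much faster into the C6–I bond (weaker bond, β-carbon of the enone) than into the C3–Br bond, so the bromide is kept for the next step.

Step 7
Reactants: 8 3-bromo-5-methoxy-2-(methoxymethyl)-6-Ar-4H-pyran-4-one
Product: 9 5-methoxy-2-(methoxymethyl)-4-oxo-6-Ar-4H-pyran-3-carboxylic acid
Conditions: Pd(OAc)2 (5 mol%), Xantphos (6 mol%), CO (1 atm), H2O (10 equiv), Et3N (3 equiv), 1,4-dioxane, 80 °C; aq. citric acid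
Reagents that add atoms: carbon monoxide, [C-]#[O+]; water, O
Why: Palladium-catalysed hydroxycarbonylation of the alkenyl bromide (oxidative addition, CO insertion, hydrolysis of the acyl palladium species) should give the acid under conditions mild enough for the MOM ethers and the acidic C8 methylene.

Step 8
Reactants: 10 dimethyl methoxymalonate
Product: 11 potassium methyl methoxymalonate (potassium 2,3-dimethoxy-3-oxopropanoate)
Conditions: KOH (1.0 equiv), MeOH, 0 °C to rt; evaporation
Reagents that add atoms: potassium hydroxide, [K+].[OH-]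
Why: Mono-saponification of a malonate diester should stop after one ester because the carboxylate formed deactivates the second, as in the standard preparation of potassium alkyl malonates.

Step 9
Reactants: 9 5-methoxy-2-(methoxymethyl)-4-oxo-6-Ar-4H-pyran-3-carboxylic acid; 11 potassium methyl methoxymalonate
Product: 14 methyl 2-methoxy-3-[5-methoxy-2-(methoxymethyl)-4-oxo-6-Ar-4H-pyran-3-yl]-3-oxopropanoate (racemic), via acyl imidazole 12 (not isolated), via magnesium half-malonate 13 (not isolated)
Conditions: 9, 1,1'-carbonyldiimidazole (1.1 equiv), THF, rt; separately 11 (2.0 equiv), MgCl2 (1.0 equiv), Et3N (2.5 equiv), THF, rt; combine, rt to 45 °C; cold 0.5 M HCl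
Reagents that add atoms: none
Why: In this Masamune–Brooks decarboxylative Claisen condensation the magnesium enolate of half-malonate 13 should C-acylate acyl imidazole 12 and lose CO2, giving the α-methoxy β-keto ester under nearly neutral conditions that leave the acidic C8 methylene and the MOM ethers alone.

Step 10
Reactants: 14 methyl 2-methoxy-3-[5-methoxy-2-(methoxymethyl)-4-oxo-6-Ar-4H-pyran-3-yl]-3-oxopropanoate
Product: 17 5,7-dihydroxy-3,6,8,4'-tetramethoxy-3',5'-bis(methoxymethoxy)flavone, via dilithium dianion 15 (not isolated), via ring A triketone 16 (not isolated)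
Conditions: LiN(SiMe3)2 (3.5 equiv), THF, −78 °C to rt; AcOH quench
Reagents that add atoms: none
Why: Proposed new method: the first equivalent of LiN(SiMe3)2 should enolise the β-keto ester at C6 and the second should remove a C8 proton, made acidic through C8a=C4a by the C4 and C5 carbonyls, to give dianion 15; its C8 carbon adds to the C7 ester carbonyl, methoxide leaves, and triketone 16 enolises at once to the arene, which takes up the remaining base as phenolate. The closest known reaction types are the intermolecular lateral Claisen acylation of 2-alkyl-4-pyranone dienolates and the Dieckmann aromatisation of polyketo esters; new is their intramolecular pairing with a methoxymethyl group as the donor. Ring A closes in a 6-exo-trig mode (6-enolendo-exo-trig for the dienolate) with formation of C7–C8. No lasting stereocentre arises, because C6 and C8 of 16 become sp2 on tautomerisation. The step needs site selectivity between the two carbanion centres and enough reactivity from an ester that sits next to an enolate: only C8 can reach C7 through a six-membered transition state, while C6 has no electrophile within reach and attack of C8 on C5 would give a four-membered ring. Lithium bridging O4, O5 and the C6 methoxy oxygen should turn the ester towards C8, and aromatisation makes the closure irreversible and fixes the alternating hydroxy and methoxy pattern already present in the chain.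

Step 11
Reactants: 17 5,7-dihydroxy-3,6,8,4'-tetramethoxy-3',5'-bis(methoxymethoxy)flavone
Product: 18 3,5,6,7,8,4'-hexamethoxy-3',5'-bis(methoxymethoxy)flavone
Conditions: Me2SO4 (6 equiv), K2CO3 (8 equiv), acetone, reflux
Reagents that add atoms: dimethyl sulfate, COS(=O)(=O)OC
Why: Williamson O-methylation should cap the 7-hydroxyl readily and the hydrogen-bonded 5-hydroxyl under the excess-reagent reflux conditions routine for polymethoxyflavones, while the MOM ethers are stable to base.

Step 12
Reactants: 18 3,5,6,7,8,4'-hexamethoxy-3',5'-bis(methoxymethoxy)flavone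
Product: 19 3',5'-dihydroxy-3,5,6,7,8,4'-hexamethoxyflavone
Conditions: 2 M aq. HCl/MeOH 1:10, 45 °C
Reagents that add atoms: none
Why: Acid-catalysed acetal solvolysis should remove both MOM groups as dimethoxymethane, whereas the aryl methyl ethers, including the peri 5-methoxy group, need far stronger acid or a Lewis acid to cleave.

**Compound list** (Ar = 4-methoxy-3,5-bis(methoxymethoxy)phenyl)

1 | 2-methoxyresorcinol | COc1c(O)cccc1O | starting material
2 | 2-methoxy-1,3-bis(methoxymethoxy)benzene | COCOc1cccc(OCOC)c1OC | intermediate
3 | 2-[4-methoxy-3,5-bis(methoxymethoxy)phenyl]-4,4,5,5-tetramethyl-1,3,2-dioxaborolane | COCOc1cc(B2OC(C)(C)C(C)(C)O2)cc(OCOC)c1OC | intermediate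
4 | kojic acid | O=c1cc(CO)occ1O | starting material
5 | 5-hydroxy-2-(hydroxymethyl)-6-iodo-4H-pyran-4-one | O=c1cc(CO)oc(I)c1O | intermediate
6 | 6-iodo-5-methoxy-2-(methoxymethyl)-4H-pyran-4-one | COCc1cc(=O)c(OC)c(I)o1 | intermediate
7 | 3-bromo-6-iodo-5-methoxy-2-(methoxymethyl)-4H-pyran-4-one | COCc1oc(I)c(OC)c(=O)c1Br | intermediate
8 | 3-bromo-5-methoxy-2-(methoxymethyl)-6-Ar-4H-pyran-4-one | COCc1oc(-c2cc(OCOC)c(OC)c(OCOC)c2)c(OC)c(=O)c1Br | intermediate
9 | 5-methoxy-2-(methoxymethyl)-4-oxo-6-Ar-4H-pyran-3-carboxylic acid | COCc1oc(-c2cc(OCOC)c(OC)c(OCOC)c2)c(OC)c(=O)c1C(=O)O | intermediate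
10 | dimethyl methoxymalonate | COC(C(=O)OC)C(=O)OC | starting material
11 | potassium methyl methoxymalonate | COC(C(=O)OC)C(=O)[O-].[K+] | intermediate
12 | 1-[5-methoxy-2-(methoxymethyl)-4-oxo-6-Ar-4H-pyran-3-carbonyl]imidazole | COCc1oc(-c2cc(OCOC)c(OC)c(OCOC)c2)c(OC)c(=O)c1C(=O)n1ccnc1 | intermediate
13 | magnesium bis(methyl methoxymalonate) | COC(C(=O)OC)C(=O)[O-].COC(C(=O)OC)C(=O)[O-].[Mg+2] | intermediate
14 | methyl 2-methoxy-3-[5-methoxy-2-(methoxymethyl)-4-oxo-6-Ar-4H-pyran-3-yl]-3-oxopropanoate (racemic) | COCc1oc(-c2cc(OCOC)c(OC)c(OCOC)c2)c(OC)c(=O)c1C(=O)C(OC)C(=O)OC | intermediate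
15 | dilithium salt of the C6,C8-dianion of 14 (cross-conjugated dienolate form) | [Li+].[Li+].COC=C1OC(-c2cc(OCOC)c(OC)c(OCOC)c2)=C(OC)C([O-])=C1C([O-])=C(OC)C(=O)OC | intermediate
16 | 3,6,8-trimethoxy-2-Ar-6H-chromene-4,5,7(8H)-trione (mixture of labile diastereomers) | COCOc1cc(-c2oc3c(c(=O)c2OC)C(=O)C(OC)C(=O)C3OC)cc(OCOC)c1OC | intermediate
17 | 5,7-dihydroxy-3,6,8,4'-tetramethoxy-3',5'-bis(methoxymethoxy)flavone | COCOc1cc(-c2oc3c(OC)c(O)c(OC)c(O)c3c(=O)c2OC)cc(OCOC)c1OC | intermediate
18 | 3,5,6,7,8,4'-hexamethoxy-3',5'-bis(methoxymethoxy)flavone | COCOc1cc(-c2oc3c(OC)c(OC)c(OC)c(OC)c3c(=O)c2OC)cc(OCOC)c1OC | intermediate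
19 | 3',5'-dihydroxy-3,5,6,7,8,4'-hexamethoxyflavone | COc1c(O)cc(-c2oc3c(OC)c(OC)c(OC)c(OC)c3c(=O)c2OC)cc1O | target

**Step count and risks**

Total step count: 12. Longest linear sequence: 9 steps (kojic acid 4 to target 19 through steps 3, 4, 5, 6, 7, 9, 10, 11 and 12).

Steps most likely to fail:

1. Step 10 (proposed new method).
 - What may go wrong: the C7 ester is conjugated with the C6 enolate and may be too poor an acceptor. The dianion would then survive until the quench, or the excess amide base would add to the pyranone at C8a and open ring C.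
 - Fallback, with known reactions: the ring A bond that closes is C5–C6 and the roles of donor and acceptor are exchanged. The fallback sets out from acid 9, which is esterified (MeI, KHCO3, DMF) to methyl 5-methoxy-2-(methoxymethyl)-4-oxo-6-Ar-4H-pyran-3-carboxylate F1. Its only acidic site, the C8 methylene, is deprotonated (LiN(SiMe3)2, 2.2 equiv, THF, −78 °C) and acylated with methyl methoxyacetate in a lateral Claisen condensation. This should give methyl 2-(1,3-dimethoxy-2-oxopropyl)-5-methoxy-4-oxo-6-Ar-4H-pyran-3-carboxylate F2 (racemic). LDA (2.5 equiv, THF, −78 to 0 °C) should then generate the C6,C8-dianion, whose terminal C6 enolate attacks the ring ester. This is a Dieckmann closure of the kind that turns 2-(2-oxoalkyl)benzoates into 1,3-naphthalenediols. Tautomerisation gives 17, where the route is rejoined.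

2. Step 9.
 - What may go wrong: acyl imidazole 12 is flanked by the C4 carbonyl and the methoxymethyl group, so C-acylation may be slower than decarboxylation of the magnesium half-malonate to methyl methoxyacetate.
 - Fallback: a crossed Claisen acylation of a preformed lithium ester enolate by an acid chloride replaces the decarboxylative acylation. It sets out from 9, which with 1-chloro-N,N,2-trimethylprop-1-en-1-amine (CH2Cl2, 0 °C) should give, under neutral conditions, 5-methoxy-2-(methoxymethyl)-4-oxo-6-Ar-4H-pyran-3-carbonyl chloride F3. This is added at −78 °C to methyl methoxyacetate that has been deprotonated with LiN(SiMe3)2 (2.2 equiv, THF). An AcOH quench leads back to 14.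

3. Step 7.
 - What may go wrong: oxidative addition at the hindered, electron-rich C3–Br bond may be slow, and a palladium hydride formed from CO and water may then replace bromine by hydrogen.
 - Fallback: a stoichiometric organometallic carboxylation takes the place of the catalytic carbonylation. It sets out from 8, where bromine–magnesium exchange (iPrMgCl·LiCl, THF, −40 °C) should give chloro[5-methoxy-2-(methoxymethyl)-4-oxo-6-Ar-4H-pyran-3-yl]magnesium F4, stabilised by chelation with the neighbouring methoxymethyl oxygen. CO2 gas at −40 °C and acidification with cold 0.5 M HCl then lead back to 9.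

Further compounds
F1 | step 10 | methyl 5-methoxy-2-(methoxymethyl)-4-oxo-6-Ar-4H-pyran-3-carboxylate | COCc1oc(-c2cc(OCOC)c(OC)c(OCOC)c2)c(OC)c(=O)c1C(=O)OC
F2 | step 10 | methyl 2-(1,3-dimethoxy-2-oxopropyl)-5-methoxy-4-oxo-6-Ar-4H-pyran-3-carboxylate (racemic) | COCC(=O)C(OC)c1oc(-c2cc(OCOC)c(OC)c(OCOC)c2)c(OC)c(=O)c1C(=O)OC
F3 | step 9 | 5-methoxy-2-(methoxymethyl)-4-oxo-6-Ar-4H-pyran-3-carbonyl chloride | COCc1oc(-c2cc(OCOC)c(OC)c(OCOC)c2)c(OC)c(=O)c1C(=O)Cl
F4 | step 7 | chloro[5-methoxy-2-(methoxymethyl)-4-oxo-6-Ar-4H-pyran-3-yl]magnesium | COCc1oc(-c2cc(OCOC)c(OC)c(OCOC)c2)c(OC)c(=O)c1[Mg]Cl
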